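## Retrosynthetic overview

1. Target ⇒ lancerodiol + 4-methoxybenzoyl chloride (last step); the C6 carbinol ⇐ C4–OH-directed reduction of a bicyclic ene-1,4-dione (C6 and C9 ketones).
2. Key step, both carbocycles from an open chain in one flask: a furan is unmasked to a (Z)-ene-dione methyl ketone, then aldol condensation C5→C1 closes the five-membered ring first and a 7-endo Michael addition C10→C1 closes the seven-membered ring second (sets C1 and C5).
3. Furan (masked cis-ene-dione, C6–C10) ⇐ Nozaki–Hiyama–Kishi union of a keto-aldehyde (C1–C6) with (Z)-4-iodo-3-methylbut-3-en-2-one (C7–C10).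
4. Keto-aldehyde ⇐ ozonolysis of (S)-terpinen-4-ol, whose carbinol carbon becomes C4 and relays all other stereocentres; iodoenone ⇐ but-3-yn-2-ol.
5. Locants are daucane locants: C1 (quaternary, Me), C4 (C–OH, iPr), C5 (ring-fusion H), C6 (C–O), C7=C8(Me), C9 (C=O), C10 (CH2).

Assumption: (S)-(+)-terpinen-4-ol 1 is purchased (or upgraded) to ≥98% ee; the (−)-enantiomer would give the antipode of the target.

## Route

Step 1
Reactants: 1 (S)-(+)-terpinen-4-ol
Product: 2 (3S)-3-hydroxy-6-oxo-3-(propan-2-yl)heptanal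
Conditions: O3, CH2Cl2/MeOH 4:1, −78 °C; Me2S, −78 °C → rt; used crude
Reagents that add atoms: ozone ([O-][O+]=O)
Why: Ozonolysis with reductive work-up cleaves the only C=C into the C1 methyl ketone and the C6 aldehyde and leaves the tertiary carbinol stereocentre (C4) untouched.

Step 2
Reactants: 3 but-3-yn-2-ol (racemic)
Product: 4 (Z)-4-iodo-3-methylbut-3-en-2-ol (racemic)
Conditions: MeMgBr (3 equiv), CuI (10 mol%), THF, −10 °C → rt; I2, −78 → 0 °C
Reagents that add atoms: methylmagnesium bromide (C[Mg]Br); iodine (II)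
Why: Cu-catalysed anti-carbomagnesiation of the propargylic alkoxide places Me on C3 and a chelated Mg on C4 cis to the carbinol, so iodinolysis with retention gives only the (Z)-vinyl iodide (the racemic carbinol centre is oxidised away in step 3).

Step 3
Reactants: 4 (Z)-4-iodo-3-methylbut-3-en-2-ol
Product: 5 (Z)-4-iodo-3-methylbut-3-en-2-one
Conditions: MnO2 (15 equiv), CH2Cl2, rt, dark
Reagents that add atoms: none
Why: Chemoselective MnO2 oxidation of the allylic alcohol gives the β-iodo enone without touching the vinyl iodide or its geometry.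

Step 4
Reactants: 2 (3S)-3-hydroxy-6-oxo-3-(propan-2-yl)heptanal; 5 (Z)-4-iodo-3-methylbut-3-en-2-one
Product: 7 (5S)-6-(4,5-dimethylfuran-2-yl)-5-hydroxy-5-(propan-2-yl)hexan-2-one, via Z-hydroxyenone 6 (not isolated)
Conditions: CrCl2 (4 equiv), NiCl2 (2 mol%), DMF, rt; aq. work-up; PPTS (5 mol%), CH2Cl2, rt
Reagents that add atoms: none
Why: The Nozaki–Hiyama–Kishi coupling is selective for the aldehyde over the methyl ketone and tolerates the free tertiary alcohol, and the (Z)-γ-hydroxy enone closes to its hemiketal and is dehydrated to the furan (a masked cis-ene-1,4-dione), so the new carbinol centre need not be controlled.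

Step 5
Reactants: 7 (5S)-6-(4,5-dimethylfuran-2-yl)-5-hydroxy-5-(propan-2-yl)hexan-2-one
Product: 10 (3R,3aR,8aR)-3-hydroxy-6,8a-dimethyl-3-(propan-2-yl)-1,2,3,3a,8,8a-hexahydroazulene-4,7-dione, via ene-dione 8 (not isolated), via cyclopentenyl dienedione 9 (not isolated)
Conditions: DMDO (1.1 equiv), acetone, −20 °C; evaporate; LiCl (3 equiv), DBU (2 equiv), MeCN (0.01 M), 0 → 45 °C
Reagents that add atoms: dimethyldioxirane (CC1(C)OO1)
Why: Proposed new method: DMDO opens the 2,5-dialkylfuran to the (Z)-ene-dione 8 (known), Li+/DBU soft enolisation at C5 of the Li-chelated β-hydroxy ketone gives a 5-exo aldol condensation onto the C1 methyl ketone (9), and the C10 enolate of the cis-held acetyl group then adds 7-endo to C1 (formally an 8π closure of an oxido-heptatrienyl anion), the C4–O···Li···O=C6 chelate tilting the C7–C10 arm onto the isopropyl face so that C10 bonds cis to iPr and Me ends cis to OH, while C5 (α to the C6 ketone) equilibrates to the trans-fused epimer with the acyl group anti to iPr; the competing 4-hydroxycyclopentenone aldols of the cis-ene-dione are reversible whereas dehydration and the Michael step are not; closest known reaction types are aldol-condensation/intramolecular-Michael (Robinson-type) double annulations and furan-oxidation/ene-dione cyclisation cascades.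

Step 6
Reactants: 10 (3R,3aR,8aR)-3-hydroxy-6,8a-dimethyl-3-(propan-2-yl)-1,2,3,3a,8,8a-hexahydroazulene-4,7-dione
Product: 11 lancerodiol, (3R,3aS,4S,8aR)-3,4-dihydroxy-6,8a-dimethyl-3-(propan-2-yl)-2,3,3a,4,8,8a-hexahydro-1H-azulen-7-one
Conditions: Me4NBH(OAc)3 (5 equiv), MeCN/AcOH 1:1, −30 → −20 °C
Reagents that add atoms: none
Why: Evans–Saksena hydroxyl-directed reduction: boron exchanges onto the C4–OH and hydride is delivered internally only to the β-hydroxy ketone carbonyl C6 from the C4–O face, giving the 1,3-anti diol (6S in daucane locants) and sparing the C9 enone carbonyl.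

Step 7
Reactants: 11 lancerodiol; 12 4-methoxybenzoyl chloride
Product: 13 lancerodiol p-methoxybenzoate, (3R,3aS,4S,8aR)-3-hydroxy-6,8a-dimethyl-7-oxo-3-(propan-2-yl)-1,2,3,3a,4,7,8,8a-octahydroazulen-4-yl 4-methoxybenzoate
Conditions: Et3N (3 equiv), DMAP (0.2 equiv), CH2Cl2, 0 °C → rt
Reagents that add atoms: none
Why: DMAP-catalysed acyl transfer esterifies the secondary allylic C6–OH, while the tertiary C4 carbinol is too hindered to react.

## Compound list

1 | (S)-(+)-terpinen-4-ol, (1S)-4-methyl-1-(propan-2-yl)cyclohex-3-en-1-ol | CC1=CC[C@](O)(C(C)C)CC1 | starting material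
2 | (3S)-3-hydroxy-6-oxo-3-(propan-2-yl)heptanal | O=CC[C@](O)(C(C)C)CCC(C)=O | intermediate
3 | but-3-yn-2-ol (racemic) | CC(O)C#C | starting material
4 | (Z)-4-iodo-3-methylbut-3-en-2-ol (racemic) | CC(O)/C(C)=C\I | intermediate
5 | (Z)-4-iodo-3-methylbut-3-en-2-one | CC(=O)/C(C)=C\I | intermediate
6 | (3Z,7S)-5,7-dihydroxy-3-methyl-7-(propan-2-yl)undec-3-ene-2,10-dione (C5 epimers, not isolated) | CC(=O)/C(C)=C\C(O)C[C@](O)(C(C)C)CCC(C)=O | intermediate
7 | (5S)-6-(4,5-dimethylfuran-2-yl)-5-hydroxy-5-(propan-2-yl)hexan-2-one | Cc1oc(C[C@](O)(C(C)C)CCC(C)=O)cc1C | intermediate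
8 | (3Z,7S)-7-hydroxy-3-methyl-7-(propan-2-yl)undec-3-ene-2,5,10-trione (not isolated) | CC(=O)/C(C)=C\C(=O)C[C@](O)(C(C)C)CCC(C)=O | intermediate
9 | (2Z)-1-[(5R)-5-hydroxy-2-methyl-5-(propan-2-yl)cyclopent-1-en-1-yl]-3-methylpent-2-ene-1,4-dione (not isolated) | CC(=O)/C(C)=C\C(=O)C1=C(C)CC[C@@]1(O)C(C)C | intermediate
10 | (3R,3aR,8aR)-3-hydroxy-6,8a-dimethyl-3-(propan-2-yl)-1,2,3,3a,8,8a-hexahydroazulene-4,7-dione (trans-fused) | O=C1C=C(C)C(=O)C[C@@]2(C)CC[C@@](O)(C(C)C)[C@H]12 | intermediate
11 | lancerodiol, (3R,3aS,4S,8aR)-3,4-dihydroxy-6,8a-dimethyl-3-(propan-2-yl)-2,3,3a,4,8,8a-hexahydro-1H-azulen-7-one | O[C@H]1C=C(C)C(=O)C[C@@]2(C)CC[C@@](O)(C(C)C)[C@H]12 | intermediate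
12 | 4-methoxybenzoyl chloride | COc1ccc(C(=O)Cl)cc1 | starting material
13 | lancerodiol p-methoxybenzoate, (3R,3aS,4S,8aR)-3-hydroxy-6,8a-dimethyl-7-oxo-3-(propan-2-yl)-1,2,3,3a,4,7,8,8a-octahydroazulen-4-yl 4-methoxybenzoate | COc1ccc(C(=O)O[C@H]2C=C(C)C(=O)C[C@@]3(C)CC[C@@](O)(C(C)C)[C@H]23)cc1 | target

## Step count and risks

Total step count: 7. Longest linear sequence: 6 (3 → 4 → 5 → 7 → 10 → 11 → 13); from 1 it is 5.

Steps most likely to fail:

Step 5 (double cyclisation). This is the boldest step and has no direct precedent. The risks are the wrong aldol regiochemistry (C2 onto C6), diversion of the cis-ene-dione into 4-hydroxycyclopentenones, a sluggish 7-endo Michael addition, and the wrong face at C1. Fallback: give up the one-pot closure and close the rings one at a time, with the first closure under enamine control. Set out from 2: piperidinium acetate (benzene, 60 °C) condenses the aldehyde α-carbon onto the methyl ketone to give the enal (5R)-5-hydroxy-2-methyl-5-(propan-2-yl)cyclopent-1-ene-1-carbaldehyde F1. NHK coupling of this enal with 5, then PPTS, gives the furan (1R)-2-(4,5-dimethylfuran-2-yl)-3-methyl-1-(propan-2-yl)cyclopent-2-en-1-ol F2. DMDO opens this furan to 9, which then only has to undergo the 7-endo Michael closure (LiCl/DBU) to rejoin the route at 10.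

Step 4 (NHK coupling and furan formation). The β-iodo enone may couple poorly with the sensitive β-hydroxy aldehyde, or the aldehyde may dehydrate. Fallback: replace the polar C6–C7 bond formation by a radical one. Set out from 2: decatungstate-photocatalysed hydroacylation (TBADT 2 mol%, 365 nm, MeCN) of commercial 3-methylbut-3-en-2-one with the aldehyde C–H of 2 gives the 1,4-diketone (3RS,7S)-7-hydroxy-3-methyl-7-(propan-2-yl)undecane-2,5,10-trione F3. Paal–Knorr cyclodehydration (PPTS, toluene, 60 °C) returns to the route at 7.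

Step 6 (directed reduction). Triacetoxyborohydride may not exchange onto the hindered tertiary C4–OH, or may reduce the ene-dione unselectively. Fallback: tether the hydride through silicon. Set out from 10: iPr2SiHCl, imidazole, DMF gives the hydridosilyl ether (3R,3aR,8aR)-3-{[di(propan-2-yl)silyl]oxy}-6,8a-dimethyl-3-(propan-2-yl)-1,2,3,3a,8,8a-hexahydroazulene-4,7-dione F4. SnCl4 (cat.), CH2Cl2, −80 °C triggers intramolecular hydrosilylation of the C6 ketone from the C4–O face to give lancerodiol 3,4-O-di(propan-2-yl)silylene acetal F5. HF·pyridine removes silicon and returns to the route at 11.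

Further compounds
F1 | step 5 | (5R)-5-hydroxy-2-methyl-5-(propan-2-yl)cyclopent-1-ene-1-carbaldehyde | O=CC1=C(C)CC[C@@]1(O)C(C)C
F2 | step 5 | (1R)-2-(4,5-dimethylfuran-2-yl)-3-methyl-1-(propan-2-yl)cyclopent-2-en-1-ol | Cc1oc(C2=C(C)CC[C@@]2(O)C(C)C)cc1C
F3 | step 4 | (3RS,7S)-7-hydroxy-3-methyl-7-(propan-2-yl)undecane-2,5,10-trione | CC(=O)C(C)CC(=O)C[C@](O)(C(C)C)CCC(C)=O
F4 | step 6 | (3R,3aR,8aR)-3-{[di(propan-2-yl)silyl]oxy}-6,8a-dimethyl-3-(propan-2-yl)-1,2,3,3a,8,8a-hexahydroazulene-4,7-dione | O=C1C=C(C)C(=O)C[C@@]2(C)CC[C@@](O[SiH](C(C)C)C(C)C)(C(C)C)[C@H]12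
F5 | step 6 | lancerodiol 3,4-O-di(propan-2-yl)silylene acetal | CC(C)[Si]3(C(C)C)O[C@H]1C=C(C)C(=O)C[C@@]2(C)CC[C@@](O3)(C(C)C)[C@H]12
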